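**Retrosynthetic overview**
1. Target ⇐ cis-epoxy alcohol 16 (trans-diaxial MeOH opening with desilylation) ⇐ cyclohexenol 15 (OH-directed epoxidation) ⇐ diene carbinol 14 (RCM).
2. 14 ⇐ chelation-controlled allylation of 2-acyl-dihydrobenzofuran 12 ⇐ trans-2-acetyl compound 10 (C2 equilibrated trans to C3).
3. 10 ⇐ epoxidation, 5-exo cyclisation and oxidation of the o-(pent-3-en-2-yl)phenol 8.
4. Key step: 8 ⇐ aromatic Claisen rearrangement of the (S,E)-aryl pent-3-en-2-yl ether 7, which forms C3a–C3 with 1,3-chirality transfer; 7 ⇐ dihydroconiferyl alcohol 1 + methyl (R)-2-chloropropanoate 2.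
5. Ring order: arene bought → dihydrofuran (step 6) → cyclohexene (step 10). Stereo relay: C–Cl centre of 2 → C3 → C2 → C1′ → C5′/C4′.

Assumption: the target SMILES reads as (2S,3R) on the dihydrobenzofuran and (1′S,4′S,5′S) on the cyclohexane; 1 and 2 are catalogue compounds (2 being the lactic-acid-derived chloride).

Shorthand: TBS = tert-butyldimethylsilyl; "Bf" = (2S,3R)-3-[(TBSO)methyl]-7-methoxy-5-[3-(TBSO)propyl]-2,3-dihydro-1-benzofuran-2-yl.

**Step 1**
Reactants: 1 (4-(3-hydroxypropyl)-2-methoxyphenol), 2 (methyl (R)-2-chloropropanoate)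
Product: 3, methyl (2S)-2-[4-(3-hydroxypropyl)-2-methoxyphenoxy]propanoate
Conditions: K2CO3, MeCN, 60 °C
Reagents that add atoms: none (all atoms from 1 and 2)
Why: Williamson SN2 etherification; only the phenoxide is formed under carbonate, and it displaces the activated α-chloride with inversion (R → S).

**Step 2**
Reactants: 3, 4 (triethyl phosphonoacetate)
Product: 5, ethyl (2E,4S)-4-[4-(3-hydroxypropyl)-2-methoxyphenoxy]pent-2-enoate
Conditions: DIBAL-H (2.2 equiv), CH2Cl2, −78 °C; then 4/NaH, THF, −78 °C → rt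
Reagents that add atoms: none beyond 4 (DIBAL-H delivers H only)
Why: One-pot half-reduction and Horner–Wadsworth–Emmons olefination; it is E-selective, and the epimerisable α-aryloxy aldehyde is trapped in situ so the stereocentre is kept.

**Step 3**
Reactants: 5
Product: 6, (2E,4S)-4-[4-(3-hydroxypropyl)-2-methoxyphenoxy]pent-2-en-1-ol
Conditions: DIBAL-H (3.5 equiv), CH2Cl2, −78 → 0 °C
Reagents that add atoms: none
Why: 1,2-Reduction of the enoate to the allylic alcohol; the alkene geometry and the stereocentre are untouched.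

**Step 4**
Reactants: 6
Product: 7, (2E,4S)-1-(TBSO)-4-{2-methoxy-4-[3-(TBSO)propyl]phenoxy}pent-2-ene
Conditions: TBSCl (2.4 equiv), imidazole, DMF, rt
Reagents that add atoms: TBSCl, CC(C)(C)[Si](C)(C)Cl
Why: Silylation of both primary alcohols; they must be masked for the later oxidation, enolate and Lewis-acid steps, and both come off in the final acidic step.

**Step 5 (key step)**
Reactants: 7
Product: 8, 2-[(2R,3E)-1-(TBSO)pent-3-en-2-yl]-6-methoxy-4-[3-(TBSO)propyl]phenol
Conditions: PhNEt2, 180–190 °C, sealed tube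
Reagents that add atoms: none
Why: Aromatic Claisen [3,3]-sigmatropic rearrangement to the only free ortho position; the chair transition state with the methyl equatorial transfers the (S) C–O centre suprafacially to the (R) benzylic carbon (future C3) and gives the E-propenyl group.

**Step 6**
Reactants: 8
Product: 9, 1-{(3R)-3-[(TBSO)methyl]-7-methoxy-5-[3-(TBSO)propyl]-2,3-dihydro-1-benzofuran-2-yl}ethan-1-ol (mixture at C2 and the carbinol, used as such)
Conditions: mCPBA, NaHCO3, CH2Cl2, 0 °C; then K2CO3, MeOH, rt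
Reagents that add atoms: mCPBA, OOC(=O)c1cccc(Cl)c1
Why: Prilezhaev epoxidation followed by phenoxide 5-exo-tet epoxide opening closes the dihydrofuran; the two new centres need no control because one is oxidised and the other equilibrated in step 7.

**Step 7**
Reactants: 9
Product: 10, 1-(Bf)ethan-1-one (2,3-trans)
Conditions: Dess–Martin periodinane, NaHCO3, CH2Cl2, rt; then DBU (0.3 equiv), CH2Cl2, rt
Reagents that add atoms: none
Why: Dess–Martin oxidation gives the α-aryloxy ketone, and reversible enolisation at C2 funnels both epimers to the more stable 2,3-trans isomer, so C2 (S) is set by C3.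

**Step 8**
Reactants: 10, 11 (allyl bromide)
Product: 12, 1-(Bf)pent-4-en-1-one
Conditions: LDA (1.05 equiv), THF, −78 °C; then 11, DMPU, −78 → −40 °C
Reagents that add atoms: none beyond 11
Why: Kinetic deprotonation occurs at the unhindered methyl group rather than the oxygenated C2 methine, and SN2 allylation of that enolate installs the C2′–C3′–C4′ arm.

**Step 9**
Reactants: 12, 13 (allyltrimethylsilane)
Product: 14, (4S)-4-(Bf)octa-1,7-dien-4-ol
Conditions: 13 (2 equiv), TiCl4 (1.2 equiv), CH2Cl2, −78 °C (ketone and silane premixed)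
Reagents that add atoms: none beyond 13 (allyl group; SiMe3 is lost)
Why: Chelation-controlled Hosomi–Sakurai allylation; Ti bridges the carbonyl and ring O1 (supported by the neighbouring 7-OMe), and the allyl group attacks the face syn to C2–H and anti to C3, giving 1′S.

**Step 10**
Reactants: 14
Product: 15, (1S)-1-(Bf)cyclohex-3-en-1-ol
Conditions: Grubbs II (3 mol %), CH2Cl2 (0.01 M), 40 °C
Reagents that add atoms: none
Why: Ring-closing metathesis of the allyl and butenyl arms forms the six-membered ring with the alkene at C4′=C5′; no stereocentre is touched.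

**Step 11**
Reactants: 15
Product: 16, (1S,3S,6R)-3-(Bf)-7-oxabicyclo[4.1.0]heptan-3-ol (epoxide cis to the tertiary OH)
Conditions: VO(acac)2 (5 mol %), t-BuOOH, CH2Cl2, 0 °C → rt
Reagents that add atoms: tert-butyl hydroperoxide, CC(C)(C)OO
Why: Vanadium-catalysed hydroxyl-directed epoxidation of the homoallylic alcohol delivers oxygen to the face bearing the pseudo-axial C1′–OH.

**Step 12**
Reactants: 16
Product: 17, target
Conditions: p-TsOH·H2O (0.2 equiv), MeOH, rt
Reagents that add atoms: methanol, CO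
Why: Acid-catalysed methanolysis follows the Fürst–Plattner trans-diaxial rule in the half-chair with the bulky C1′ substituent equatorial and OH axial, so MeOH attacks the distal carbon C4′ with inversion (4′S-OMe) and leaves the 5′S-OH cis to the 1′-OH; both TBS ethers are cleaved in the same pot.

**Compound list**
1 | 4-(3-hydroxypropyl)-2-methoxyphenol (dihydroconiferyl alcohol) | COc1cc(CCCO)ccc1O | starting material
2 | methyl (2R)-2-chloropropanoate | C[C@@H](Cl)C(=O)OC | starting material
3 | methyl (2S)-2-[4-(3-hydroxypropyl)-2-methoxyphenoxy]propanoate | C[C@H](Oc1ccc(CCCO)cc1OC)C(=O)OC | intermediate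
4 | triethyl phosphonoacetate | CCOC(=O)CP(=O)(OCC)OCC | starting material
5 | ethyl (2E,4S)-4-[4-(3-hydroxypropyl)-2-methoxyphenoxy]pent-2-enoate | C[C@H](Oc1ccc(CCCO)cc1OC)/C=C/C(=O)OCC | intermediate
6 | (2E,4S)-4-[4-(3-hydroxypropyl)-2-methoxyphenoxy]pent-2-en-1-ol | C[C@H](Oc1ccc(CCCO)cc1OC)/C=C/CO | intermediate
7 | bis-TBS ether of 6 | C[C@H](Oc1ccc(CCCO[Si](C)(C)C(C)(C)C)cc1OC)/C=C/CO[Si](C)(C)C(C)(C)C | intermediate
8 | 2-[(2R,3E)-1-(TBSO)pent-3-en-2-yl]-6-methoxy-4-[3-(TBSO)propyl]phenol | C/C=C/[C@@H](CO[Si](C)(C)C(C)(C)C)c1cc(CCCO[Si](C)(C)C(C)(C)C)cc(OC)c1O | intermediate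
9 | 1-{(3R)-3-[(TBSO)methyl]-7-methoxy-5-[3-(TBSO)propyl]-2,3-dihydrobenzofuran-2-yl}ethan-1-ol (diastereomer mixture) | COc1cc(CCCO[Si](C)(C)C(C)(C)C)cc2c1OC(C(C)O)[C@H]2CO[Si](C)(C)C(C)(C)C | intermediate
10 | 1-(Bf)ethan-1-one, (2S,3R) | COc1cc(CCCO[Si](C)(C)C(C)(C)C)cc2c1O[C@H](C(C)=O)[C@H]2CO[Si](C)(C)C(C)(C)C | intermediate
11 | allyl bromide | C=CCBr | starting material
12 | 1-(Bf)pent-4-en-1-one | COc1cc(CCCO[Si](C)(C)C(C)(C)C)cc2c1O[C@H](C(=O)CCC=C)[C@H]2CO[Si](C)(C)C(C)(C)C | intermediate
13 | allyltrimethylsilane | C=CC[Si](C)(C)C | starting material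
14 | (4S)-4-(Bf)octa-1,7-dien-4-ol | COc1cc(CCCO[Si](C)(C)C(C)(C)C)cc2c1O[C@H]([C@@](O)(CC=C)CCC=C)[C@H]2CO[Si](C)(C)C(C)(C)C | intermediate
15 | (1S)-1-(Bf)cyclohex-3-en-1-ol | COc1cc(CCCO[Si](C)(C)C(C)(C)C)cc2c1O[C@H]([C@]1(O)CCC=CC1)[C@H]2CO[Si](C)(C)C(C)(C)C | intermediate
16 | (1S,3S,6R)-3-(Bf)-7-oxabicyclo[4.1.0]heptan-3-ol | COc1cc(CCCO[Si](C)(C)C(C)(C)C)cc2c1O[C@H]([C@]1(O)CC[C@H]3O[C@H]3C1)[C@H]2CO[Si](C)(C)C(C)(C)C | intermediate
17 | (1S,3S,4S)-1-[(2S,3R)-3-(hydroxymethyl)-5-(3-hydroxypropyl)-7-methoxy-2,3-dihydro-1-benzofuran-2-yl]-4-methoxycyclohexane-1,3-diol | COc1cc(CCCO)cc2c1O[C@H]([C@]1(O)CC[C@H](OC)[C@@H](O)C1)[C@H]2CO | target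

**Totals**
Total steps: 12. Longest linear sequence: 12 (from 1 or 2).

**Three steps most likely to fail**
- **Step 9 (C1′ configuration).** The aryl-ether oxygen is a weak donor, so the chelate may not hold and Felkin–Anh addition would give the 1′R epimer. Fallback: swap the two arms and the control model. Pd-catalysed α-vinylation of the enolate of 10 gives the allyl ketone, and 3-butenylMgBr/CeCl3 added under non-chelating Felkin–Anh control gives the same 1′S carbinol 14 from the opposite facial preference.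
- **Step 8 (mono-allylation of the methyl ketone).** Proton transfer, over-alkylation or competing C2 enolisation could erode the yield. Fallback: avoid enolate chemistry. Cyclise 8 by Pd(II)/benzoquinone oxidative (Wacker-type) cyclisation to the 2-vinyl dihydrobenzofuran, ozonise to the 2-carbaldehyde (equilibrate to trans), add 3-butenylMgBr and oxidise to 12.
- **Step 12 (regiochemistry of epoxide opening).** Reaction through the other half-chair would give the 4′-OH/5′-OMe isomer. Fallback: bring the methoxy carbon in earlier. Alkylate in step 8 with 2-methoxyallyl bromide, close the ring by enol-ether RCM to the 4-methoxycyclohex-3-enol, and hydroborate–oxidise; boron adds β to OMe, which fixes the trans-4′-OMe/5′-OH regiochemistry, with borane delivered from the C1′ alkoxyborane.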